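**Retrosynthetic overview**
- The target is unmasked last from a 6-bromo methyl ester: the aryl C–Br becomes C–OH and the ester is saponified in one operation.
- The (2Z)-enoate comes from a Still–Gennari olefination of a γ,δ-unsaturated aldehyde with an α-homoprenyl phosphonoacetate.
- Key disconnection: the C–C bond beside the (6E)-trisubstituted alkene, made by a Johnson–Claisen [3,3]-sigmatropic rearrangement of a secondary isopropenyl carbinol. That carbinol comes from the prenyl terminus of linalool by epoxidation and base isomerisation.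
- Only one ring is formed (the benzene ring is bought): the 2H-pyran, closed early by ring-closing metathesis of a styrene/vinyl aryl ether.
- The aryl ether comes from SNAr of the alkoxide of (R)-linalool (1) on 5-bromo-2-fluoro-3-methylbenzaldehyde (2). The C–O bond of the only stereocentre is bought and never broken.

Assumption: (R)-(−)-linalool of ≥97% ee (ho-wood grade) and compound 2 are taken as catalogue materials; the product ee equals that of the linalool used.

**Step 1**
Reactants: 1, (R)-(−)-linalool [(3R)-3,7-dimethylocta-1,6-dien-3-ol]; 2, 5-bromo-2-fluoro-3-methylbenzaldehyde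
Product: 3, 5-bromo-2-{[(3R)-3,7-dimethylocta-1,6-dien-3-yl]oxy}-3-methylbenzaldehyde
Conditions: KHMDS (1.05 equiv), THF, 0 °C, 15 min; then 2 (1.2 equiv), THF/DMF, 0 °C → rt
Reagents that add atoms: none
Why: SNAr (addition–elimination) of the pre-formed tertiary potassium alkoxide at the C–F bond activated by the ortho-CHO and para-Br; the carbinol C–O bond is untouched, so the (R) centre is carried over with retention.

**Step 2**
Reactants: 3
Product: 4, 5-bromo-2-{[(3R)-3,7-dimethylocta-1,6-dien-3-yl]oxy}-1-ethenyl-3-methylbenzene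
Conditions: Ph3PCH3Br, KOtBu, THF, 0 °C → rt
Reagents that add atoms: methyltriphenylphosphonium bromide, C[P+](c1ccccc1)(c1ccccc1)c1ccccc1.[Br-]
Why: Wittig methylenation of a non-enolisable aryl aldehyde under basic conditions that leave the acid-sensitive tertiary allylic aryl ether and the aryl bromide alone.

**Step 3**
Reactants: 4
Product: 5, 2-[(3R)-3-(4-bromo-2-ethenyl-6-methylphenoxy)-3-methylpent-4-en-1-yl]-3,3-dimethyloxirane (about 1:1 epimers at the oxirane CH)
Conditions: mCPBA (1.05 equiv), NaHCO3, CH2Cl2, 0 °C
Reagents that add atoms: mCPBA, OOC(=O)c1cccc(Cl)c1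
Why: Prilezhaev epoxidation is selective for the electron-rich trisubstituted alkene over the two monosubstituted alkenes, and it also removes the prenyl group as a competitor in the metathesis; the new epoxide centre is uncontrolled and is destroyed later.

**Step 4**
Reactants: 5
Product: 6, (2R)-6-bromo-2-[2-(3,3-dimethyloxiran-2-yl)ethyl]-2,8-dimethyl-2H-chromene (epimers at the oxirane CH)
Conditions: Grubbs II (3–5 mol %), CH2Cl2 (0.01 M), 40 °C
Reagents that add atoms: none
Why: Ring-closing olefin metathesis of the styrene with the vinyl group on the quaternary carbon gives the six-membered 2H-chromene with loss of ethylene, without touching the stereocentre.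

**Step 5**
Reactants: 6
Product: 7, 1-[(2R)-6-bromo-2,8-dimethyl-2H-chromen-2-yl]-4-methylpent-4-en-3-ol (about 1:1 epimers at C3)
Conditions: Et2Al(TMP) (from LiTMP + Et2AlCl, 2.5 equiv), toluene, 0 °C → rt
Reagents that add atoms: none
Why: Yamamoto aluminium-amide epoxide-to-allylic-alcohol isomerisation removes a proton from the less hindered methyl group and opens the tertiary C–O bond, giving the secondary isopropenyl carbinol regioselectively; its configuration is irrelevant.

**Step 6**
Reactants: 7
Product: 8, ethyl (4E)-7-[(2R)-6-bromo-2,8-dimethyl-2H-chromen-2-yl]-4-methylhept-4-enoate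
Conditions: MeC(OEt)3 (8 equiv), EtCO2H (10 mol %), 125–135 °C, 2–3 h, EtOH distilled off
Reagents that add atoms: triethyl orthoacetate, CCOC(C)(OCC)OCC
Why: Johnson–Claisen [3,3]-sigmatropic rearrangement of the in-situ ketene acetal through a chair transition state with the large chain equatorial forms the new C–C bond and the (E)-trisubstituted alkene (typically ≥95:5), and both carbinol epimers converge.

**Step 7**
Reactants: 8
Product: 9, (4E)-7-[(2R)-6-bromo-2,8-dimethyl-2H-chromen-2-yl]-4-methylhept-4-enal
Conditions: DIBAL-H (1.05 equiv), CH2Cl2, −78 °C; Rochelle salt work-up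
Reagents that add atoms: none
Why: Low-temperature DIBAL-H partial reduction of the ester stops at the aldehyde through the stable tetrahedral aluminium hemiacetal, and nothing else in the molecule is reducible under these conditions.

**Step 8**
Reactants: 10, methyl 2-[bis(2,2,2-trifluoroethoxy)phosphoryl]acetate; 11, 5-bromo-2-methylpent-2-ene
Product: 12, methyl 2-[bis(2,2,2-trifluoroethoxy)phosphoryl]-6-methylhept-5-enoate (racemic)
Conditions: NaH (1.0 equiv), DMSO, rt; then 11, NaI (cat.), rt → 50 °C
Reagents that add atoms: none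
Why: SN2 C-alkylation of the stabilised phosphonoacetate anion with a primary homoallylic bromide (Finkelstein-assisted) installs the homoprenyl branch.

**Step 9**
Reactants: 9; 12
Product: 13, methyl (2Z,6E)-9-[(2R)-6-bromo-2,8-dimethyl-2H-chromen-2-yl]-6-methyl-2-(4-methylpent-3-en-1-yl)nona-2,6-dienoate
Conditions: 12 (1.3 equiv), KHMDS (1.25 equiv), 18-crown-6 (4 equiv), THF, −78 °C; then 9, −78 °C, 3 h
Reagents that add atoms: none
Why: Still–Gennari modification of the Horner–Wadsworth–Emmons olefination, where the electron-poor trifluoroethyl phosphonate with a dissociated potassium counter-ion eliminates under kinetic control to place the ester cis to the new chain (Z, typically ≥10:1).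

**Step 10**
Reactants: 13
Product: 14, (R)-sargachromenol [(2Z,6E)-9-[(2R)-6-hydroxy-2,8-dimethyl-2H-chromen-2-yl]-6-methyl-2-(4-methylpent-3-en-1-yl)nona-2,6-dienoic acid]
Conditions: Pd2(dba)3 (2.5 mol %), t-BuXPhos (10 mol %), KOH (6 equiv), degassed 1,4-dioxane/H2O (1:1), 80 °C; then 1 M HCl to pH 3 under Ar
Reagents that add atoms: potassium hydroxide, [K+].[OH-]; water, O
Why: Buchwald-type Pd-catalysed hydroxylation converts the aryl bromide to the phenol while the same aqueous KOH saponifies the methyl ester, and the C2–O bond and both alkene geometries are not involved.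

**Compound list**
1 | (R)-(−)-linalool | C=C[C@](C)(O)CCC=C(C)C | starting material
2 | 5-bromo-2-fluoro-3-methylbenzaldehyde | O=Cc1cc(Br)cc(C)c1F | starting material
3 | 5-bromo-2-{[(3R)-3,7-dimethylocta-1,6-dien-3-yl]oxy}-3-methylbenzaldehyde | C=C[C@](C)(Oc1c(C)cc(Br)cc1C=O)CCC=C(C)C | intermediate
4 | 5-bromo-2-{[(3R)-3,7-dimethylocta-1,6-dien-3-yl]oxy}-1-ethenyl-3-methylbenzene | C=C[C@](C)(Oc1c(C)cc(Br)cc1C=C)CCC=C(C)C | intermediate
5 | 2-[(3R)-3-(4-bromo-2-ethenyl-6-methylphenoxy)-3-methylpent-4-en-1-yl]-3,3-dimethyloxirane (epimers at oxirane CH) | C=C[C@](C)(Oc1c(C)cc(Br)cc1C=C)CCC1OC1(C)C | intermediate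
6 | (2R)-6-bromo-2-[2-(3,3-dimethyloxiran-2-yl)ethyl]-2,8-dimethyl-2H-chromene (epimers at oxirane CH) | CC1(C)OC1CC[C@]1(C)C=Cc2cc(Br)cc(C)c2O1 | intermediate
7 | 1-[(2R)-6-bromo-2,8-dimethyl-2H-chromen-2-yl]-4-methylpent-4-en-3-ol (epimers at C3) | C=C(C)C(O)CC[C@]1(C)C=Cc2cc(Br)cc(C)c2O1 | intermediate
8 | ethyl (4E)-7-[(2R)-6-bromo-2,8-dimethyl-2H-chromen-2-yl]-4-methylhept-4-enoate | CCOC(=O)CC/C(C)=C/CC[C@]1(C)C=Cc2cc(Br)cc(C)c2O1 | intermediate
9 | (4E)-7-[(2R)-6-bromo-2,8-dimethyl-2H-chromen-2-yl]-4-methylhept-4-enal | O=CCC/C(C)=C/CC[C@]1(C)C=Cc2cc(Br)cc(C)c2O1 | intermediate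
10 | methyl 2-[bis(2,2,2-trifluoroethoxy)phosphoryl]acetate | COC(=O)CP(=O)(OCC(F)(F)F)OCC(F)(F)F | starting material
11 | 5-bromo-2-methylpent-2-ene | CC(C)=CCCBr | starting material
12 | methyl 2-[bis(2,2,2-trifluoroethoxy)phosphoryl]-6-methylhept-5-enoate (racemic) | COC(=O)C(CCC=C(C)C)P(=O)(OCC(F)(F)F)OCC(F)(F)F | intermediate
13 | methyl (2Z,6E)-9-[(2R)-6-bromo-2,8-dimethyl-2H-chromen-2-yl]-6-methyl-2-(4-methylpent-3-en-1-yl)nona-2,6-dienoate | CC(C)=CCC/C(=C/CC/C(C)=C/CC[C@]1(C)C=Cc2cc(Br)cc(C)c2O1)C(=O)OC | intermediate
14 | (R)-sargachromenol | CC(C)=CCC/C(=C/CC/C(C)=C/CC[C@]1(C)C=Cc2cc(O)cc(C)c2O1)C(=O)O | target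

**Totals**
Total steps: 10.
Longest linear sequence: 9 (steps 1–7, 9, 10); step 8 is a one-step side branch.

**Three steps most likely to fail**
1. Step 1. A hindered tertiary alkoxide must attack a fluoride flanked by Me and CHO, and may instead add to the aldehyde (Tishchenko-type side reactions) or stall. Fallback: run the SNAr on 5-bromo-2-fluoro-3-methylbenzonitrile, which is better activated and has no carbonyl to attack, then reveal aldehyde 3 with DIBAL-H (one extra step).
2. Step 6. About 130 °C with the 2H-chromene in place risks partial erosion of ee through reversible thermal oxa-6π ring opening or acid-assisted C2–O ionisation, and some E/Z leakage; ee should be checked by chiral HPLC here. Fallback: Ireland–Claisen rearrangement of the acetate of 7 (LDA, TMSCl, −78 °C → rt) to the γ,δ-unsaturated acid, then LiAlH4 reduction and Dess–Martin oxidation to 9, all at or below room temperature.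
3. Step 10. Hot aqueous KOH may partly isomerise the Z-enoate, the electron-rich phenol is air-sensitive in base, and diaryl ether formation can compete. Fallback: convert the C–Br bond through boron instead (Miyaura borylation of 13 with B2pin2, Pd(dppf)Cl2, KOAc, then NaBO3 oxidation to the phenol), followed by a separate LiOH saponification at room temperature.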